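I have small amounts of E and X to go on, and I want from them one rate: how fast X and E exchange. Z comes back from that step, so with c_Z constant the exchange is pseudo-first-order, its rate in proportion to c_Z.

| setting | Saturday's | Monday's | flask |
|---|---|---|---|
| G | 0.050 M | 0.075 M | 0.050 M |
| J | 0.045 M | 0.045 M | 0.0450 M |
| Z | 25 µM | 25 µM | 25 µM |
| remark | the very flask that is asked about, followed so far | run made earlier |  |
| time |  |  | 6.0 d |

Saturday's run (percent of the G charged)

| time / h | E / % | X / % |
|---|---|---|
| 1.33 | 5.1 | 14.3 |
| 4.00 | 12.3 | 31.0 |
| 8.00 | 13.3 | 36.5 |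
| 12.0 | 15.9 | 37.2 |
| 15.0 | 14.3 | 39.8 |
| 20.0 | 15.6 | 38.7 |
| 25.0 | 15.5 | 39.3 |

Monday's run (percent of the G charged)

| time / d | E / % | X / % |
|---|---|---|
| 0.333 | 8.4 | 20.0 |
| 0.500 | 7.9 | 24.1 |
| 0.833 | 9.6 | 21.2 |
| 1.25 | 8.1 | 23.0 |
| 1.67 | 9.2 | 22.8 |
| 3.00 | 7.8 | 23.7 |
| 4.00 | 8.6 | 22.6 |

(standard deviation of a reading: 1 percentage point)

- share of E in E plus X at 25 min
- share of E in E plus X at 8.0 h
- share of E in E plus X at 6.0 d
- which of E and X there is more of at 6.0 d

- what may be going on: X + Z <-> E + Z; G + J -> D; J + Z + Q -> Z + X; G + Z -> Z + Q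

At the start of Saturday's flask, which is the flask asked about, E and X together grow by 0.146 /h of the G charged, averaged to the first reading. The plateau of that run reads a share of E of 28.3%. The scheme lets E go back to X, and I take the net flow into E to shrink as the share nears that value.

At 1.33 h, E reads 0.4 percentage points short of that share, less than the 1.6 points between two neighbouring plateau readings. Under a steady feed, the shortfall is the share times the feed over the exchange rate. Taking the plateau gap as a rough size for a shortfall hidden in the scatter gives a rate of 2.58 /h. This is an estimate and no bound: each reading scatters by 1 point, and slower rates stay open. My exchange half-time is then roughly 0.268 h.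

That is far shorter than 6.0 d, so the share should stand at its plateau at 8.0 h and 6.0 d, with X ahead. At 25 min, a steady feed from zero leaves it at 11.0%.

The forecast says 18%, 28% and 28%, with X ahead, adding: “At 25 min the share is below equilibrium, but poorly pinned down.” At 25 min my number is lower than its number.

The flask gives 12.4%, 27.9% and 28.1%, with X ahead at 40.2% against 15.7%.

    X + Z ⇌ E + Z, rate k1*[Z]*[X] forward; the back reaction follows from the equilibrium constant (K = 0.390, k = 13.5 /M/s)
    G + J → D (k = 0.00345 /M/s)
    J + Z + Q → Z + X (k = 280 /M²/s)
    G + Z → Z + Q (k = 7.38 /M/s)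

The early share lies 5.6 points below the forecast, and 25 min is 1.55 of my half-times. With the return of E to X taken away, the share at 25 min rises from 12.4% to 16.6%, and the lead at 6.0 d turns.

With 1.0 × 10⁻⁴ M of Z, my half-time becomes 0.0671 h, and the steady-feed reckoning gives 21.8% at 25 min. That flask gives 24.0%.

All runs were generated by integration on assumed constants.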